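**Plan**
1. Numbering: guaiacyl arm C7–C8–C9, central syringyl arm C7'–C8'–C9', glycerol arm C7''–C8''–C9''. Ring A = C7–O–C9'–C8'–C8 and ring B = C7'–O–C9–C8–C8'. The target is the endo,exo-furofuran (7R,8S,7'S,8'S) carrying a threo (7''R,8''R) 8''–O–4' ether.
2. Enabling feature: C7 is benzylic and para to the guaiacyl hydroxyl, which can be kept as the only free phenol, and the oxygen on C7 is the C9' oxygen. Ring A is therefore the internal alcohol adduct of a p-quinone methide, and its C7–O bond is the first skeletal cut.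
3. Further cuts: saturation of a C7=C8 arylidene, C9–O of ring B (Williamson closure), C7=C8 (aldol condensation with O-benzylvanillin), C7'–C8' (anti-aldol of a succinyl imide), C7''–C8'' (syn glycolate aldol), O4'–C8'' (phenol alkylation).
4. Forward: the silylated glycerol arm is built on a cyanophenol and unmasked to aldehyde 11. Anti-aldol and lactonisation give a cis-lactone that already holds the ring B oxygen. Arylidene formation, reduction and cycloetherification give ring B, hydrogenation frees the phenol and C9'–OH, anodic closure gives ring A, and fluoride ends the route.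
5. Stereochemistry: C7''/C8'' and C7'/C8' come from (S)-4-benzyloxazolidinone auxiliaries (boron syn-aldol, magnesium anti-aldol). C8 comes from hydrogen delivery anti to the two cis substituents of ring B, and C7 from exo-selective closure on the folded bicycle.

Key step: step 16

Abbreviations: R* = (1R,2R)-1,3-bis(tert-butyldimethylsilyloxy)-1-[3,5-dimethoxy-4-(triisopropylsilyloxy)phenyl]propan-2-yl (attached through C8''); ArS = 3,5-dimethoxy-4-(R*O)phenyl; Xc = (4S)-4-benzyl-2-oxo-1,3-oxazolidin-3-yl.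
Assumption: the magnesium-catalysed anti-aldol of 14 is taken to show the sense known for N-propionyl imides (attack on the chelated Z-enolate anti to the C4 benzyl group). E geometry is drawn for 22–25, but either alkene isomer would serve.

Step 1
Reactants: 1 (4S)-4-benzyl-3-(chloroacetyl)-1,3-oxazolidin-2-one; 2 4-hydroxy-3,5-dimethoxybenzonitrile
Product: 3 (4S)-4-benzyl-3-[(4-cyano-2,6-dimethoxyphenoxy)acetyl]-1,3-oxazolidin-2-one
Conditions: K2CO3, NaI (cat.), acetone, rt to 40 °C
Reagents that add atoms: none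
Why: Williamson ether synthesis with in situ Finkelstein activation, in which the acidic, weakly basic cyanophenoxide should displace halide at the α-carbon by SN2 much faster than it attacks either imide carbonyl, the auxiliary stereocentre not being involved.

Step 2
Reactants: 4 syringaldehyde (4-hydroxy-3,5-dimethoxybenzaldehyde)
Product: 5 3,5-dimethoxy-4-(triisopropylsilyloxy)benzaldehyde
Conditions: i-Pr3SiCl, imidazole, DMF, rt
Reagents that add atoms: chlorotriisopropylsilane, CC(C)[Si](Cl)(C(C)C)C(C)C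
Why: Routine imidazole-promoted O-silylation of a phenol, chosen because a triisopropylsilyl ether wedged between two methoxy groups should outlast the basic, hydridic and weakly acidic steps up to the final fluoride treatment.

Step 3
Reactants: 3 aryloxyacetyl imide; 5 3,5-dimethoxy-4-(triisopropylsilyloxy)benzaldehyde
Product: 7 (4S)-4-benzyl-3-{(2S,3R)-2-(4-cyano-2,6-dimethoxyphenoxy)-3-hydroxy-3-[3,5-dimethoxy-4-(triisopropylsilyloxy)phenyl]propanoyl}-1,3-oxazolidin-2-one (syn), via dibutylboron Z-enolate 6 (not isolated)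
Conditions: n-Bu2BOTf, Et3N, CH2Cl2, −78 to 0 °C; 5, −78 to 0 °C; pH 7 buffer, MeOH, 30% H2O2, 0 °C
Reagents that add atoms: none
Why: Evans syn-aldol reaction of an aryloxyacetyl (glycolate-type) imide, in which Z-enolate 6 reacts through a Zimmerman–Traxler chair on the face remote from the auxiliary benzyl group and so sets C8'' and C7'' together in the syn (threo) relationship with the sense that becomes (7''R,8''R) after reduction.

Step 4
Reactants: 7 syn-aldol imide
Product: 8 4-({(1R,2R)-1,3-dihydroxy-1-[3,5-dimethoxy-4-(triisopropylsilyloxy)phenyl]propan-2-yl}oxy)-3,5-dimethoxybenzonitrile (threo diol)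
Conditions: LiBH4, MeOH (1 equiv), THF, 0 °C
Reagents that add atoms: none
Why: Reductive removal of the oxazolidinone with LiBH4, which reduces the activated exocyclic imide carbonyl to C9''H2OH without touching the nitrile, the aryl silyl ether or either stereocentre.

Step 5
Reactants: 8 threo diol
Product: 9 3,5-dimethoxy-4-(R*O)benzonitrile (bis-tert-butyldimethylsilyl ether of 8)
Conditions: t-BuMe2SiOTf, 2,6-lutidine, CH2Cl2, 0 °C
Reagents that add atoms: tert-butyldimethylsilyl trifluoromethanesulfonate, CC(C)(C)[Si](C)(C)OS(=O)(=O)C(F)(F)F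
Why: Silyl triflate silylation of a primary and a hindered secondary benzylic alcohol under a non-nucleophilic base, done so that C9'–OH will be the only free alcohol at the electrolysis and all three silyl groups fall in one final operation.

Step 6
Reactants: 9 silylated nitrile
Product: 11 3,5-dimethoxy-4-(R*O)benzaldehyde (ArS–CHO), via N-diisobutylalumino aldimine 10 (not isolated)
Conditions: i-Bu2AlH, toluene, −78 °C; aq potassium sodium tartrate, rt
Reagents that add atoms: water, O
Why: Partial reduction of an aryl nitrile with i-Bu2AlH, in which one hydride adds to give aldimine 10 that resists further reduction at low temperature and is hydrolysed to the aldehyde on work-up, the silyl ethers being inert.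

Step 7
Reactants: 12 (4S)-4-benzyl-1,3-oxazolidin-2-one; 13 methyl 4-chloro-4-oxobutanoate
Product: 14 methyl 4-oxo-4-Xc-butanoate (succinyl imide)
Conditions: n-BuLi, THF, −78 °C; 13, −78 to 0 °C
Reagents that add atoms: none
Why: Standard N-acylation of the lithiated oxazolidinone with an acid chloride, the methyl ester being far less electrophilic at −78 °C.

Step 8
Reactants: 11 ArS–CHO; 14 succinyl imide
Product: 15 methyl (3R)-3-[(S)-ArS(trimethylsilyloxy)methyl]-4-oxo-4-Xc-butanoate (anti; C8' R and C7' S)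
Conditions: MgCl2 (20 mol %), Et3N, Me3SiCl, EtOAc, rt
Reagents that add atoms: chlorotrimethylsilane, C[Si](C)(C)Cl
Why: Magnesium-halide-catalysed direct anti-aldol reaction of an N-acyloxazolidinone with a non-enolisable electron-rich aromatic aldehyde, in which only the chelated imide is soft-enolised, its Z-enolate should add through a boat-like transition state on the face opposite the benzyl group to set C8' and C7' anti, and silylation of the aldolate makes the addition irreversible and releases MgCl2.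

Step 9
Reactants: 15 anti-aldol silyl ether
Product: 17 (2S,3R)-2-ArS-5-oxooxolane-3-carboxylic acid (cis-lactone acid), via hydroxy acid monoester 16 (not isolated)
Conditions: LiOH, 30% H2O2, THF–H2O, 0 °C; Na2SO3; KHSO4 (pH 3); pyridinium p-toluenesulfonate (cat.), CH2Cl2, rt
Reagents that add atoms: hydrogen peroxide (as LiOOH), OO
Why: Hydroperoxide cleavage of the imide at the exocyclic carbonyl followed by acid-induced loss of the trimethylsilyl group and γ-lactonisation of 16, in which the C7'–O bond is never broken, so the anti-aldol relationship is translated into the cis-disubstituted lactone while the cold, brief base exposure should spare the hindered aryl silyl ether.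

Step 10
Reactants: 17 cis-lactone acid
Product: 18 (4S,5S)-5-ArS-4-(hydroxymethyl)oxolan-2-one
Conditions: BH3·SMe2, THF, 0 °C to rt; MeOH
Reagents that add atoms: none
Why: Chemoselective borane reduction of a carboxylic acid beside a γ-lactone, well known for paraconic-type acids, under neutral conditions that should not trigger migration of the lactone onto the new primary alcohol.

Step 11
Reactants: 18 hydroxymethyl lactone
Product: 19 (4S,5S)-5-ArS-4-(benzyloxymethyl)oxolan-2-one
Conditions: BnOC(=NH)CCl3, CF3SO3H (5 mol %), CH2Cl2–cyclohexane, 0 °C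
Reagents that add atoms: benzyl 2,2,2-trichloroacetimidate, N=C(OCc1ccccc1)C(Cl)(Cl)Cl
Why: Acid-catalysed O-benzylation with a trichloroacetimidate, chosen because it avoids the alkoxide that would translactonise and because the benzyl ether later falls in the same hydrogenation that saturates C7=C8.

Step 12
Reactants: 19 benzyloxymethyl lactone; 20 4-benzyloxy-3-methoxybenzaldehyde (O-benzylvanillin)
Product: 22 (3E,4S,5S)-5-ArS-3-(4-benzyloxy-3-methoxybenzylidene)-4-(benzyloxymethyl)oxolan-2-one, via aldol acetate 21 (not isolated)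
Conditions: LiN(SiMe3)2, THF, −78 °C; 20; Ac2O, −78 to 0 °C; DBU, rt
Reagents that add atoms: none
Why: One-flask aldol condensation (aldol addition after deprotonation at C8, O-acetylation of the aldolate, E1cB elimination with DBU) that should give the conjugated E-arylidene lactone, C8' carrying no acidifying group and therefore keeping its configuration.

Step 13
Reactants: 22 arylidene lactone
Product: 23 (1S,2S,3E)-1-ArS-4-(4-benzyloxy-3-methoxyphenyl)-2-(benzyloxymethyl)-3-(hydroxymethyl)but-3-en-1-ol (allylic diol)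
Conditions: i-Bu2AlH (4 equiv), CH2Cl2, −78 to 0 °C; aq potassium sodium tartrate
Reagents that add atoms: none
Why: Exhaustive 1,2-reduction of an α,β-unsaturated lactone with i-Bu2AlH to the allylic diol, which leaves the C7=C8 bond, the ethers and the C7' and C8' stereocentres untouched.

Step 14
Reactants: 23 allylic diol
Product: 25 (2S,3S,4E)-2-ArS-4-(4-benzyloxy-3-methoxybenzylidene)-3-(benzyloxymethyl)oxolane (ring B), via primary allylic tosylate 24 (not isolated)
Conditions: NaH, THF, 0 °C; 1-tosylimidazole, 0 °C to rt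
Reagents that add atoms: none
Why: Intramolecular Williamson etherification, in which the less hindered primary allylic alkoxide is sulfonylated selectively and the C7' alkoxide displaces tosylate from C9 by a 5-exo-tet SN2 attack, so ring B closes with retention at C7' because its C–O bond is not involved.

Step 15
Reactants: 25 arylidene tetrahydrofuran
Product: 26 (2S,3S,4S)-2-ArS-4-(4-hydroxy-3-methoxybenzyl)-3-(hydroxymethyl)oxolane (all-cis)
Conditions: H2 (1 atm), 10% Pd/C, EtOAc–EtOH, rt
Reagents that add atoms: none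
Why: Heterogeneous catalytic hydrogenation with concurrent benzyl ether hydrogenolysis, precedented for 4-arylidene-2-aryltetrahydrofuran lignan precursors, in which the catalyst can reach only the face of C7=C8 opposite the cis aryl and benzyloxymethyl groups, so the new C8–H bond forms there and the benzyl arm ends cis to both.

Step 16
Reactants: 26 all-cis hydroxymethyl benzyl tetrahydrofuran
Product: 28 (7R,8S,7'S,8'S)-furofuran with exo 4-hydroxy-3-methoxyphenyl at C7 and endo ArS at C7' (tris-silyl ether of the target), via p-quinone methide 27 (not isolated)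
Conditions: graphite anode, Pt cathode, undivided cell, constant current (about 2.1 F/mol), LiClO4 (0.1 M), 2,6-lutidine, MeCN–(CF3)2CHOH 9:1, about 3 mM, rt
Reagents that add atoms: none
Why: Proposed new method: at the anode the lutidine-associated guaiacyl phenol of 26, the only group oxidisable at low potential because every oxygen on the two syringyl rings is alkylated or silylated, should lose two electrons and two protons (O–H and C7–H) to give p-quinone methide 27, while protons are reduced to H2 at the cathode. The C9' hydroxyl then adds to C7 in a 5-exo-trig conjugate addition that restores the aromatic ring and closes ring A cis-fused to ring B. The closest known reactions are the quinone-oxidant (DDQ) cyclisation of p-hydroxybenzyl lignans to 2-aryltetrahydrofurans and the anodic benzylic alkoxylation of 4-alkylphenols, but the anodic intramolecular version on an ortho-unblocked guaiacyl lignan has not been described. The new stereocentre C7 is controlled by the bicyclic framework, since the methide should react in the rotamer that turns its six-membered ring away from the concave face already filled by the endo aryl group at C7', which places the guaiacyl group exo (7R). Selectivity over radical coupling at the free C5 position, ipso capture at C1 to a six-membered spirodienone and re-oxidation of the product phenol is sought through high dilution, a base that speeds C7–H loss, silyl masking of every other hydroxyl and interruption near the theoretical charge.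

Step 17
Reactants: 28 tris-silyl furofuran
Product: 29 target CNP0317965.1 (7R,8S,7'S,8'S,7''R,8''R)
Conditions: Bu4NF, AcOH, THF, 0 °C to rt
Reagents that add atoms: none
Why: Fluoride-mediated cleavage of two alkyl silyl ethers and one aryl silyl ether, buffered with acetic acid so that the phenoxides formed cannot open the benzylic ethers through quinone methides, which leaves all six stereocentres unchanged.

**Compound list**
1 | (4S)-4-benzyl-3-(chloroacetyl)-1,3-oxazolidin-2-one | O=C(CCl)N1[C@@H](Cc2ccccc2)COC1=O | starting material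
2 | 4-hydroxy-3,5-dimethoxybenzonitrile | COc1cc(C#N)cc(OC)c1O | starting material
3 | (4S)-4-benzyl-3-[(4-cyano-2,6-dimethoxyphenoxy)acetyl]-1,3-oxazolidin-2-one | COc1cc(C#N)cc(OC)c1OCC(=O)N1[C@@H](Cc2ccccc2)COC1=O | intermediate
4 | syringaldehyde | COc1cc(C=O)cc(OC)c1O | starting material
5 | 3,5-dimethoxy-4-(triisopropylsilyloxy)benzaldehyde | COc1cc(C=O)cc(OC)c1O[Si](C(C)C)(C(C)C)C(C)C | intermediate
6 | dibutylboron Z-enolate of 3 | CCCCB(CCCC)O/C(=C\Oc1c(OC)cc(C#N)cc1OC)N1[C@@H](Cc2ccccc2)COC1=O | intermediate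
7 | syn-aldol imide (2S,3R) | COc1cc(C#N)cc(OC)c1O[C@H](C(=O)N1[C@@H](Cc2ccccc2)COC1=O)[C@H](O)c1cc(OC)c(O[Si](C(C)C)(C(C)C)C(C)C)c(OC)c1 | intermediate
8 | threo (1R,2R)-diol nitrile | COc1cc(C#N)cc(OC)c1O[C@H](CO)[C@H](O)c1cc(OC)c(O[Si](C(C)C)(C(C)C)C(C)C)c(OC)c1 | intermediate
9 | 3,5-dimethoxy-4-(R*O)benzonitrile | COc1cc(C#N)cc(OC)c1O[C@H](CO[Si](C)(C)C(C)(C)C)[C@H](O[Si](C)(C)C(C)(C)C)c1cc(OC)c(O[Si](C(C)C)(C(C)C)C(C)C)c(OC)c1 | intermediate
10 | N-diisobutylalumino aldimine of 11 | CC(C)C[Al](CC(C)C)N=Cc3cc(OC)c(O[C@H](CO[Si](C)(C)C(C)(C)C)[C@H](O[Si](C)(C)C(C)(C)C)c4cc(OC)c(O[Si](C(C)C)(C(C)C)C(C)C)c(OC)c4)c(OC)c3 | intermediate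
11 | 3,5-dimethoxy-4-(R*O)benzaldehyde | O=Cc3cc(OC)c(O[C@H](CO[Si](C)(C)C(C)(C)C)[C@H](O[Si](C)(C)C(C)(C)C)c4cc(OC)c(O[Si](C(C)C)(C(C)C)C(C)C)c(OC)c4)c(OC)c3 | intermediate
12 | (4S)-4-benzyl-1,3-oxazolidin-2-one | O=C1N[C@@H](Cc2ccccc2)CO1 | starting material
13 | methyl 4-chloro-4-oxobutanoate | COC(=O)CCC(Cl)=O | starting material
14 | methyl 4-oxo-4-Xc-butanoate | COC(=O)CCC(=O)N1[C@@H](Cc2ccccc2)COC1=O | intermediate
15 | anti-aldol trimethylsilyl ether (C8' R, C7' S) | COC(=O)C[C@@H](C(=O)N1[C@@H](Cc2ccccc2)COC1=O)[C@H](O[Si](C)(C)C)c3cc(OC)c(O[C@H](CO[Si](C)(C)C(C)(C)C)[C@H](O[Si](C)(C)C(C)(C)C)c4cc(OC)c(O[Si](C(C)C)(C(C)C)C(C)C)c(OC)c4)c(OC)c3 | intermediate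
16 | (2R)-2-[(S)-ArS(hydroxy)methyl]-4-methoxy-4-oxobutanoic acid | COC(=O)C[C@@H](C(O)=O)[C@H](O)c3cc(OC)c(O[C@H](CO[Si](C)(C)C(C)(C)C)[C@H](O[Si](C)(C)C(C)(C)C)c4cc(OC)c(O[Si](C(C)C)(C(C)C)C(C)C)c(OC)c4)c(OC)c3 | intermediate
17 | (2S,3R)-2-ArS-5-oxooxolane-3-carboxylic acid (cis) | OC(=O)[C@@H]1CC(=O)O[C@@H]1c3cc(OC)c(O[C@H](CO[Si](C)(C)C(C)(C)C)[C@H](O[Si](C)(C)C(C)(C)C)c4cc(OC)c(O[Si](C(C)C)(C(C)C)C(C)C)c(OC)c4)c(OC)c3 | intermediate
18 | (4S,5S)-5-ArS-4-(hydroxymethyl)oxolan-2-one | OC[C@@H]1CC(=O)O[C@@H]1c3cc(OC)c(O[C@H](CO[Si](C)(C)C(C)(C)C)[C@H](O[Si](C)(C)C(C)(C)C)c4cc(OC)c(O[Si](C(C)C)(C(C)C)C(C)C)c(OC)c4)c(OC)c3 | intermediate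
19 | (4S,5S)-5-ArS-4-(benzyloxymethyl)oxolan-2-one | c1ccccc1COC[C@@H]2CC(=O)O[C@@H]2c3cc(OC)c(O[C@H](CO[Si](C)(C)C(C)(C)C)[C@H](O[Si](C)(C)C(C)(C)C)c4cc(OC)c(O[Si](C(C)C)(C(C)C)C(C)C)c(OC)c4)c(OC)c3 | intermediate
20 | 4-benzyloxy-3-methoxybenzaldehyde | COc1cc(C=O)ccc1OCc1ccccc1 | starting material
21 | aldol acetate of 19 and 20 (mixture at C7 and C8) | c1ccccc1COC[C@@H]2C(C(OC(C)=O)c5ccc(OCc6ccccc6)c(OC)c5)C(=O)O[C@@H]2c3cc(OC)c(O[C@H](CO[Si](C)(C)C(C)(C)C)[C@H](O[Si](C)(C)C(C)(C)C)c4cc(OC)c(O[Si](C(C)C)(C(C)C)C(C)C)c(OC)c4)c(OC)c3 | intermediate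
22 | (3E,4S,5S)-arylidene lactone | c1ccccc1COC[C@@H]2/C(=C\c5ccc(OCc6ccccc6)c(OC)c5)C(=O)O[C@@H]2c3cc(OC)c(O[C@H](CO[Si](C)(C)C(C)(C)C)[C@H](O[Si](C)(C)C(C)(C)C)c4cc(OC)c(O[Si](C(C)C)(C(C)C)C(C)C)c(OC)c4)c(OC)c3 | intermediate
23 | (1S,2S,3E)-allylic diol | OC/C(=C/c1ccc(OCc2ccccc2)c(OC)c1)[C@@H](COCc1ccccc1)[C@H](O)c3cc(OC)c(O[C@H](CO[Si](C)(C)C(C)(C)C)[C@H](O[Si](C)(C)C(C)(C)C)c4cc(OC)c(O[Si](C(C)C)(C(C)C)C(C)C)c(OC)c4)c(OC)c3 | intermediate
24 | primary allylic tosylate of 23 | Cc1ccc(cc1)S(=O)(=O)OC/C(=C/c1ccc(OCc2ccccc2)c(OC)c1)[C@@H](COCc1ccccc1)[C@H](O)c3cc(OC)c(O[C@H](CO[Si](C)(C)C(C)(C)C)[C@H](O[Si](C)(C)C(C)(C)C)c4cc(OC)c(O[Si](C(C)C)(C(C)C)C(C)C)c(OC)c4)c(OC)c3 | intermediate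
25 | (2S,3S,4E)-arylidene tetrahydrofuran | c1ccccc1COC[C@@H]2/C(=C\c5ccc(OCc6ccccc6)c(OC)c5)CO[C@@H]2c3cc(OC)c(O[C@H](CO[Si](C)(C)C(C)(C)C)[C@H](O[Si](C)(C)C(C)(C)C)c4cc(OC)c(O[Si](C(C)C)(C(C)C)C(C)C)c(OC)c4)c(OC)c3 | intermediate
26 | (2S,3S,4S)-2-ArS-4-(4-hydroxy-3-methoxybenzyl)-3-(hydroxymethyl)oxolane (all-cis) | OC[C@@H]1[C@H](Cc2ccc(O)c(OC)c2)CO[C@@H]1c3cc(OC)c(O[C@H](CO[Si](C)(C)C(C)(C)C)[C@H](O[Si](C)(C)C(C)(C)C)c4cc(OC)c(O[Si](C(C)C)(C(C)C)C(C)C)c(OC)c4)c(OC)c3 | intermediate
27 | p-quinone methide at C7 | OC[C@@H]1[C@H](C=C2C=CC(=O)C(OC)=C2)CO[C@@H]1c3cc(OC)c(O[C@H](CO[Si](C)(C)C(C)(C)C)[C@H](O[Si](C)(C)C(C)(C)C)c4cc(OC)c(O[Si](C(C)C)(C(C)C)C(C)C)c(OC)c4)c(OC)c3 | intermediate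
28 | tris-silyl ether of the target (7R,8S,7'S,8'S,7''R,8''R) | COc1cc([C@@H]2OC[C@@H]3[C@H]2CO[C@@H]3c4cc(OC)c(O[C@H](CO[Si](C)(C)C(C)(C)C)[C@H](O[Si](C)(C)C(C)(C)C)c5cc(OC)c(O[Si](C(C)C)(C(C)C)C(C)C)c(OC)c5)c(OC)c4)ccc1O | intermediate
29 | CNP0317965.1 | COc1cc([C@@H]2OC[C@@H]3[C@H]2CO[C@@H]3c2cc(OC)c(O[C@H](CO)[C@H](O)c3cc(OC)c(O)c(OC)c3)c(OC)c2)ccc1O | target

**Step count**
Total step count: 17. Longest linear sequence: 15 steps (1, 3–6, 8–17).

**Steps most likely to fail**

1. Step 16. What may go wrong: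
- coupling of the phenoxyl radical through the free C5 position;
- capture of the doubly oxidised ring at C1 by the tethered alcohol instead of loss of the C7 proton;
- further oxidation of the product phenol, whose potential is close to that of the substrate.

The fallback abandons C–H oxidation and brings the C7 oxygen in by hydroboration. It sets out from 25. BH3·THF adds to C7=C8 from the open face, with boron at the less substituted benzylic carbon, to give the C7 alkylborane F1. NaBO3·4H2O converts it into the (7S)-benzylic alcohol F2, in which C8 is already cis to its neighbours. H2 over Pd/C removes both benzyl groups to give the debenzylated 7-hydroxy compound F3. A catalytic amount of pyridinium p-toluenesulfonate in CH2Cl2 should then ionise only this most activated alcohol, and C9'–OH closes ring A. This dehydrative furofuran closure is classical and favours the exo aryl group. The fallback rejoins the route at 28.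

2. Step 8. What may go wrong:
- slow catalyst turnover or eroded anti and facial selectivity because the ester arm competes for magnesium;
- reversal of the addition before silyl capture.

The fallback replaces the catalytic closed transition state by a preformed enolate and an externally activated aldehyde. It sets out from 14 and 11. n-Bu2BOTf and i-Pr2NEt in CH2Cl2 give the dibutylboron Z-enolate F4. This is added at −78 °C to 11 precomplexed with Et2AlCl, and the open transition state on the enolate face anti to the benzyl group should give the free anti-aldol imide F5. After an oxidative work-up, the conditions of step 9 cleave the auxiliary and lactonise. The fallback rejoins the route at 17.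

3. Step 15. What may go wrong:
- hydrogenolysis of the allylic C9–O or the benzylic C7'–O bond;
- migration of the double bond into the ring before saturation, which would erase C8';
- incomplete cleavage of the primary benzyl ether.

The fallback moves the saturation to the conjugated lactone and away from palladium. It sets out from 22. NiCl2·6H2O and NaBH4 in MeOH–THF at 0 °C perform a conjugate reduction that spares benzyl ethers, and protonation of the enolate from the open face gives the all-cis saturated lactone F6. i-Bu2AlH gives the saturated diol F7. NaH and 1-tosylimidazole give, through the primary tosylate F8, the dibenzyl tetrahydrofuran F9. H2 over Pd/C then has only two benzyl ethers to cleave. The fallback rejoins the route at 26.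

**Further compounds**
F1 | step 16 | C7 alkylborane from 25 | c1ccccc1COC[C@@H]2[C@H]([C@H](B)c5ccc(OCc6ccccc6)c(OC)c5)CO[C@@H]2c3cc(OC)c(O[C@H](CO[Si](C)(C)C(C)(C)C)[C@H](O[Si](C)(C)C(C)(C)C)c4cc(OC)c(O[Si](C(C)C)(C(C)C)C(C)C)c(OC)c4)c(OC)c3
F2 | step 16 | (7S)-benzylic alcohol, dibenzyl ether | c1ccccc1COC[C@@H]2[C@H]([C@H](O)c5ccc(OCc6ccccc6)c(OC)c5)CO[C@@H]2c3cc(OC)c(O[C@H](CO[Si](C)(C)C(C)(C)C)[C@H](O[Si](C)(C)C(C)(C)C)c4cc(OC)c(O[Si](C(C)C)(C(C)C)C(C)C)c(OC)c4)c(OC)c3
F3 | step 16 | debenzylated 7-hydroxy compound | OC[C@@H]1[C@H]([C@H](O)c2ccc(O)c(OC)c2)CO[C@@H]1c3cc(OC)c(O[C@H](CO[Si](C)(C)C(C)(C)C)[C@H](O[Si](C)(C)C(C)(C)C)c4cc(OC)c(O[Si](C(C)C)(C(C)C)C(C)C)c(OC)c4)c(OC)c3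
F4 | step 8 | dibutylboron Z-enolate of 14 | CCCCB(CCCC)O/C(=C\CC(=O)OC)N1[C@@H](Cc2ccccc2)COC1=O
F5 | step 8 | free anti-aldol imide | COC(=O)C[C@@H](C(=O)N1[C@@H](Cc2ccccc2)COC1=O)[C@H](O)c3cc(OC)c(O[C@H](CO[Si](C)(C)C(C)(C)C)[C@H](O[Si](C)(C)C(C)(C)C)c4cc(OC)c(O[Si](C(C)C)(C(C)C)C(C)C)c(OC)c4)c(OC)c3
F6 | step 15 | all-cis saturated lactone | c1ccccc1COC[C@@H]2[C@H](Cc5ccc(OCc6ccccc6)c(OC)c5)C(=O)O[C@@H]2c3cc(OC)c(O[C@H](CO[Si](C)(C)C(C)(C)C)[C@H](O[Si](C)(C)C(C)(C)C)c4cc(OC)c(O[Si](C(C)C)(C(C)C)C(C)C)c(OC)c4)c(OC)c3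
F7 | step 15 | saturated diol | OC[C@@H](Cc1ccc(OCc2ccccc2)c(OC)c1)[C@@H](COCc1ccccc1)[C@H](O)c3cc(OC)c(O[C@H](CO[Si](C)(C)C(C)(C)C)[C@H](O[Si](C)(C)C(C)(C)C)c4cc(OC)c(O[Si](C(C)C)(C(C)C)C(C)C)c(OC)c4)c(OC)c3
F8 | step 15 | primary tosylate of F7 | Cc1ccc(cc1)S(=O)(=O)OC[C@@H](Cc1ccc(OCc2ccccc2)c(OC)c1)[C@@H](COCc1ccccc1)[C@H](O)c3cc(OC)c(O[C@H](CO[Si](C)(C)C(C)(C)C)[C@H](O[Si](C)(C)C(C)(C)C)c4cc(OC)c(O[Si](C(C)C)(C(C)C)C(C)C)c(OC)c4)c(OC)c3
F9 | step 15 | dibenzyl tetrahydrofuran | c1ccccc1COC[C@@H]2[C@H](Cc5ccc(OCc6ccccc6)c(OC)c5)CO[C@@H]2c3cc(OC)c(O[C@H](CO[Si](C)(C)C(C)(C)C)[C@H](O[Si](C)(C)C(C)(C)C)c4cc(OC)c(O[Si](C(C)C)(C(C)C)C(C)C)c(OC)c4)c(OC)c3
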